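## Structural features

The target is a prenylated pyranoflavanone that exists as its internal hemiketal. It contains ring A (a hexasubstituted benzene), ring C (the dihydropyran of the flavanone), ring B (a resorcinol-type benzene on C2), a 2,2-dimethyl-2H-pyran fused to ring A at C6/O7, and ring E, formed where O2' of ring B adds to C4. Rings C and E share C2, C3 and C4 and together form a 2,6-dioxabicyclo[3.3.1]nonane. Ring A carries, in order, the hemiketal carbon C4 on C4a, OMe on C5, the chromene carbon on C6, the chromene oxygen on C7, a prenyl group on C8 and O1 on C8a. The stereocentres C2 (R) and C4 (R, flavanone numbering) are the two bridgeheads, 1,3 to each other across C3. C4 is not independent, because the O2' bridge can close only on the face fixed by C2. Fragile elements are the hemiketal, the benzylic C2–O1 bond flanked by two ortho oxygens (retro-oxa-Michael opening of the keto form under base, ionisation under strong acid), and the prenyl and chromene double bonds. The real difficulty is the regiodefined hexasubstitution of ring A with three differentiated oxygens, combined with one enantiopure benzylic ether carbon that bears a hindered 2,6-dioxygenated aryl group. The key step uses the fact that ring A is an acylphloroglucinol (oxygens on C5, C7 and C8a, acyl carbon C4 on C4a) and that O1–C8a=C4a–C4=O is a vinylogous ester. Ring C can therefore be made first as a 2,3-dihydro-4H-pyran-4-one, and ring A closed onto it by joining C5 to the nucleophilic carbon C4a.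

## Logic of the disconnections

**20 to 18 (through 19).** The hemiketal bond C4–O2' and the two aryl O–CH2OMe bonds are cut. The hemiketal is the resting form of a 2'-hydroxy flavanone that has no 5-OH hydrogen bond to its ketone, so it should form by itself once the ring B phenols are free. This removes the cage and the C4 stereocentre from the problem. The forward step needs acid mild enough for the prenyl group, the chromene and the C2–O1 bond, and no alcohol solvent that could give a mixed ketal.

**18 to 17.** The O5–CH3 bond is cut. The chelated 5-OH is the last free phenol and, while free, is what steers the chromene closure to O7, so it is methylated afterwards. The forward step must be non-basic, so that C3 is never deprotonated and ring C cannot open.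

**17 to 14 and 15.** The bonds C6–C(chromene) and O7–CMe2 are cut. Ring A is reduced to a phloroglucinol with a single free ring carbon (C6), so the annulation has no positional choice on carbon. The forward step needs closure through O7 and not O5, and must leave C2 untouched.

**14 to 12 (through 13).** The C5–C4a bond is cut, which dismantles ring A completely. What remains is a dihydropyranone carrying a four-carbon keto ester chain in which the prenyl group already sits on the future C8. The forward step needs a ketene source that works without base, high dilution, and a chain that can reach only C4a.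

**12 to 9 and 10.** The C6–C7 bond is cut. The two-carbon ester unit is added to an acyl group under near-neutral magnesium conditions, because the C8–H is so acidic that a lithium enolate plus a malonyl electrophile would end in proton transfer. The gain is a carboxylic acid with one fewer carbonyl. The demand is that 9, a vinylogous β-keto acid, is handled cold and used at once.

**9 to 7 and 8.** The bond C8–CH2 of the prenyl group is cut. In 7 the carbon C8 is the only doubly activated position (α to the carboxylate, γ to the ring carbonyl), so the prenyl group enters with no regiochemical alternative. The forward step needs dianion formation at C8 and not at C3.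

**7 to 6.** The C8–C7 bond is cut, with carbon dioxide as the one-carbon electrophile. This leaves a 6-methyl dihydropyranone. The forward step needs the extended enolate through the methyl group and not the cross-conjugated C3 enolate, and ring C must stay closed.

**6 to 2 and 4.** The bonds C2–C3 and O1–C8a are cut (hetero-Diels–Alder). Ring C and the only independent stereocentre come from an achiral aldehyde and an achiral diene under a chiral catalyst. The forward step needs good facial selectivity on an ortho,ortho-disubstituted aldehyde.

**4 to 3, and 2 to 1.** The O–Si bond of 4 and the two O–CH2OMe bonds of 2 are cut. In 3 the enol ether is already on the correct carbon, so the diene is regiodefined without O-alkylating an unsymmetrical diketone. Both forward steps are routine.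

## Other disconnections considered

**Alternative 1:** The cut removes ring B (bonds C1'–C2', C2'–C3', C5'–C6') and the hemiketal bond C4–O2'. In the forward direction cyclobut-2-en-1-one A3 is heated with the C2 alkynyl ether A2 of the finished chromanone. Ring opening to a vinylketene, [2+2] addition to the electron-rich alkyne, 4π opening and 6π closure would give the ring B phenol, which adds to C4 to give the silylethyl ether A1 of 20.
- In its favour: it is highly convergent, it forms three C–C bonds and the cage in one operation, and it differentiates the two ring B oxygens. On bond-forming economy in the key step it is better than the chosen plan.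
- Against it: A2 is an enantiopure 2-alkynyl chromanone with a propargylic C2–O1 bond β to a ketone, so it is prone to retro-oxa-Michael opening and to hydration of the ynol ether. Asymmetric access to such an alkoxyalkynyl chromanone is not covered by known conjugate alkynylations. A3 is volatile and polymerises easily. The final fluoride deprotection is basic.
- Comparison: both plans build an aromatic ring by ketene electrocyclic chemistry. The chosen plan builds the ring that holds all the regiochemical problems (ring A) and sets C2 early on a simple aldehyde. Alternative 1 builds the easy ring B and leaves prenylation, chromenylation and O-differentiation of ring A to classical phenol chemistry. Step count is expected to be equal at best.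

**Alternative 2:** The cut is C2–C1' and C4–O2'. In the forward direction the chromone-3-carboxylic acid A5 takes up cyclohexane-1,3-dione A6 at C2 under a bifunctional cinchona squaramide with loss of carbon dioxide, and the dione enol oxygen closes onto C4 to give the bridged hemiketal A4.
- In its favour: C2 and the whole bicycle arise in one catalytic asymmetric step, late and convergently. Decarboxylative additions to chromone-3-carboxylic acids are an established reaction class. On convergence and on the number of operations needed to reach the cage it is better than the chosen plan.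
- Against it: A4 is not at the oxidation level of 20. Its cyclohexenone must be dehydrogenated to a phenol in the presence of the prenyl group, the chromene double bond, benzylic positions and the hemiketal, all of which are attacked by the usual quinone, halogenation–elimination or palladium/oxygen methods. A5 also needs the fully decorated ring A made beforehand.
- Comparison: the chosen plan needs no redox adjustment and no late oxidation. Both set C2 catalytically. Alternative 2 is shorter up to the cage but rests on one very uncertain aromatisation.

**Alternative 3:** The cut removes ring A (bonds C7–C8, C8a–C4a, C6–C7) and later C4–C4a. In the forward direction photochemical Wolff rearrangement of the diazoenone A8 gives a methoxy vinylketene, which combines with the enantiopure ynol ether A9 in a Danheiser benzannulation to give the phenol A7.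
- In its favour: like the chosen plan it builds ring A de novo with the prenyl group fixed at C8. It is better on one point: O5 arrives methylated and O7 free, so the methylation of a chelated phenol and the O5/O7 question disappear.
- Against it: ring C is still open after the key step. The silyl ether must be removed, the alcohol oxidised to the acid, and the ring closed by Friedel–Crafts acylation at C4a. Those acidic conditions threaten the doubly ortho-oxygenated benzylic ether, the acetals and the prenyl group. A9 is an alkynyl ether of a secondary benzylic alcohol and can fragment thermally to a ketene and an alkene.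
- Comparison: the mechanism belongs to the same family (ketene, 6π closure). The chosen plan closes ring A onto a preformed ring C, so no Friedel–Crafts step is needed, and the stereocentre is held in a ring throughout. Alternative 3 is expected to be several steps longer.

Key step: step 7

Remark: the target is read as (2R,4R) in flavanone numbering, and 12 and 14 have the same (R) configuration at C2, so no structural correction is needed; the prenyl-bearing chain carbon of 9, 11, 12 and 13 is carried as a mixture of epimers because it becomes an aromatic carbon in step 7.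

## Route

Step 1
Reactants: 1 2,6-dihydroxybenzaldehyde
Product: 2 2,6-bis(methoxymethoxy)benzaldehyde
Conditions: MOMCl, iPr2NEt, CH2Cl2, 0 °C to rt
Reagents that add atoms: chloromethyl methyl ether, COCCl
Why: O-alkylation of both phenols to acetals; the methoxymethyl ethers should tolerate amide bases, the mild Lewis acid of step 3 and 110 °C, and are removed last by dilute acid.

Step 2
Reactants: 3 (E)-4-methoxypent-3-en-2-one
Product: 4 (E)-4-methoxy-2-(trimethylsilyloxy)penta-1,3-diene
Conditions: Me3SiOTf, Et3N, Et2O, 0 °C
Reagents that add atoms: trimethylsilyl trifluoromethanesulfonate, C[Si](C)(C)OS(=O)(=O)C(F)(F)F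
Why: Soft enolisation of the vinylogous ester at its acetyl methyl group (the α' position, the usual site for β-alkoxy enones) gives the 1-alkoxy-3-siloxy diene; the enol ether is already regiodefined in 3.

Step 3
Reactants: 2 2,6-bis(methoxymethoxy)benzaldehyde; 4 (E)-4-methoxy-2-(trimethylsilyloxy)penta-1,3-diene
Product: 6 (2R)-2-[2,6-bis(methoxymethoxy)phenyl]-6-methyl-2,3-dihydro-4H-pyran-4-one, via Mukaiyama aldol adduct 5 (not isolated)
Conditions: (R)-BINOL (20 mol %), Ti(OiPr)4 (10 mol %), 4 Å molecular sieves, toluene, −20 °C; then CF3CO2H (cat.), CH2Cl2, 0 °C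
Reagents that add atoms: none
Why: Catalytic asymmetric hetero-Diels–Alder reaction by the Mukaiyama aldol–cyclisation pathway: the BINOL–titanium complex binds the aldehyde, the diene terminus attacks one carbonyl face to give 5, and acid closes ring C with loss of methanol. C2 is set here by the ligand; (R)-BINOL is expected to give the (R) product by analogy with its additions to other aromatic aldehydes, and (S)-BINOL is used if the sense proves opposite for this hindered aldehyde.

Step 4
Reactants: 6 (2R)-2-[2,6-bis(methoxymethoxy)phenyl]-6-methyl-2,3-dihydro-4H-pyran-4-one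
Product: 7 {(2R)-2-[2,6-bis(methoxymethoxy)phenyl]-4-oxo-3,4-dihydro-2H-pyran-6-yl}acetic acid
Conditions: LiN(SiMe3)2 (0.95 equiv), THF, −78 to −30 °C, then −78 °C; CO2; cold aq. HCl to pH 3
Reagents that add atoms: carbon dioxide, O=C=O
Why: Carboxylation of the extended (vinylogous) lithium enolate: a slight deficiency of the reversible amide base and brief warming should let any cross-conjugated C3 enolate equilibrate to the more delocalised dienolate, which reacts with CO2 at its terminal carbon as the dienolates of 2-methyl-4-pyranones and 6-methyl-1,3-dioxin-4-ones do. A C3-carboxylated by-product is a β-keto acid that should lose CO2 again on work-up, and bicarbonate extraction separates 7 from recovered 6.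

Step 5
Reactants: 7 {(2R)-2-[2,6-bis(methoxymethoxy)phenyl]-4-oxo-3,4-dihydro-2H-pyran-6-yl}acetic acid; 8 prenyl bromide (1-bromo-3-methylbut-2-ene)
Product: 9 2-{(2R)-2-[2,6-bis(methoxymethoxy)phenyl]-4-oxo-3,4-dihydro-2H-pyran-6-yl}-5-methylhex-4-enoic acid (both epimers at the chain carbon)
Conditions: LiN(iPr)2 (2.2 equiv), THF, −78 °C; then 8, −78 to −20 °C; cold aq. HCl to pH 3
Reagents that add atoms: none
Why: Alkylation of a carboxylic acid dianion: the second deprotonation takes place at the only doubly activated carbon (α to the carboxylate and γ to the ring carbonyl), and the allylic bromide alkylates that carbon, so the prenyl group arrives at the future C8 without a regiochemical alternative. The new centre is not controlled and need not be.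

Step 6
Reactants: 9 2-{(2R)-2-[2,6-bis(methoxymethoxy)phenyl]-4-oxo-3,4-dihydro-2H-pyran-6-yl}-5-methylhex-4-enoic acid; 10 mono-tert-butyl malonate (3-tert-butoxy-3-oxopropanoic acid)
Product: 12 tert-butyl 4-{(2R)-2-[2,6-bis(methoxymethoxy)phenyl]-4-oxo-3,4-dihydro-2H-pyran-6-yl}-7-methyl-3-oxooct-6-enoate (both epimers at C4 of the chain), via acyl imidazolide 11 (not isolated)
Conditions: 1,1'-carbonyldiimidazole, THF, 0 °C to rt; then 10, MgCl2, Et3N, THF, rt; dilute aq. HCl
Reagents that add atoms: none
Why: Masamune–Brooks homologation: the magnesium enolate of the malonate half ester attacks the acyl imidazolide and decarboxylation gives the β-keto ester under near-neutral conditions. This tolerates the acidic C8–H, which would simply protonate a lithium enolate if a malonyl electrophile were used instead.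

Step 7
Reactants: 12 tert-butyl 4-{(2R)-2-[2,6-bis(methoxymethoxy)phenyl]-4-oxo-3,4-dihydro-2H-pyran-6-yl}-7-methyl-3-oxooct-6-enoate
Product: 14 (2R)-2-[2,6-bis(methoxymethoxy)phenyl]-5,7-dihydroxy-8-(3-methylbut-2-en-1-yl)-2,3-dihydro-4H-chromen-4-one, via acylketene 13 (not isolated)
Conditions: toluene (0.005 M), 110 °C, argon, slow distillation of t-BuOH with solvent replacement
Reagents that add atoms: none
Why: Proposed new method: thermal loss of tert-butanol from the β-keto ester (the elimination known for tert-butyl acetoacetates) gives acylketene 13, whose C7 carbonyl enolises toward C8 so that the ketene, the C7=C8 enol and the C8a=C4a enol ether form a dienylketene. Six-membered closure then joins C5 to C4a, either as a thermally allowed disrotatory 6π electrocyclisation or, in polar terms, as a 6-(enolendo)-exo-dig C-acylation of the nucleophilic enol ether carbon by the ketene, and tautomerisation of the cyclohexadienone gives the phloroglucinol ring A with no change in oxidation level. The closest known reactions are the ring closure of dienylketenes in benzannulations, the aromatisation of polycarbonyl chains released as acylketenes from dioxinones or tert-butyl esters in resorcylate synthesis, and the base-mediated Claisen cyclisation of triketo esters to acylphloroglucinols; new here is a cyclic vinylogous ester carbon as the nucleophile. No stereocentre is created: the epimeric chain carbon becomes aromatic C8 and C2 takes no part. The step needs C-acylation at C4a to win over ketene dimerisation, re-addition of tert-butanol and O-acylation; C4a is the only nucleophilic atom that can reach C5 through a strain-free six-membered transition state (the oxygen atoms would give four- or eight-membered rings), high dilution suppresses bimolecular paths and the alcohol is distilled out. Because no base is present, C3 is never deprotonated, so ring C cannot open by retro-oxa-Michael elimination and the C2 configuration should be retained.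

Step 8
Reactants: 14 (2R)-2-[2,6-bis(methoxymethoxy)phenyl]-5,7-dihydroxy-8-(3-methylbut-2-en-1-yl)-2,3-dihydro-4H-chromen-4-one; 15 3-methylbut-2-enal
Product: 17 (8R)-8-[2,6-bis(methoxymethoxy)phenyl]-5-hydroxy-2,2-dimethyl-10-(3-methylbut-2-en-1-yl)-7,8-dihydro-2H,6H-pyrano[3,2-g]chromen-6-one, via ortho-quinone methide 16 (not isolated)
Conditions: 15 (2 equiv), ethylenediammonium diacetate (10 mol %), toluene, 90 °C
Reagents that add atoms: none
Why: Amine-salt-catalysed Knoevenagel-type condensation of the enal at the only free ring carbon (C6) gives the ortho-quinone methide 16, which closes by oxa-6π electrocyclisation (formal [3+3] chromene annulation). The hydrogen bond from O5–H to the C4 carbonyl should keep O5 as the phenol, so that closure uses O7.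

Step 9
Reactants: 17 (8R)-8-[2,6-bis(methoxymethoxy)phenyl]-5-hydroxy-2,2-dimethyl-10-(3-methylbut-2-en-1-yl)-7,8-dihydro-2H,6H-pyrano[3,2-g]chromen-6-one
Product: 18 (8R)-8-[2,6-bis(methoxymethoxy)phenyl]-5-methoxy-2,2-dimethyl-10-(3-methylbut-2-en-1-yl)-7,8-dihydro-2H,6H-pyrano[3,2-g]chromen-6-one
Conditions: MeOH, PPh3, DIAD, THF, 0 °C to rt
Reagents that add atoms: methanol, CO
Why: Mitsunobu etherification: the chelated phenol is acidic enough for the betaine and is methylated under neutral conditions, so C3 is never deprotonated and ring C cannot open to the chalcone.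

Step 10
Reactants: 18 (8R)-8-[2,6-bis(methoxymethoxy)phenyl]-5-methoxy-2,2-dimethyl-10-(3-methylbut-2-en-1-yl)-7,8-dihydro-2H,6H-pyrano[3,2-g]chromen-6-one
Product: 20 the target, CNP0170313.2 (bridged hemiketal, C2 R and C4 R in flavanone numbering), via free 2',6'-dihydroxy ketone 19 (not isolated)
Conditions: 2 M aq. HCl, THF, 40 °C
Reagents that add atoms: none
Why: Acid-catalysed hydrolysis of the two aryl methoxymethyl acetals liberates 19, in which one of the two equivalent ring B phenols adds to the C4 ketone (no longer stabilised by a 5-OH hydrogen bond) to give the hemiketal. The C4 configuration follows from C2 because the bridge can form on one face only; aqueous THF and not an alcohol avoids a mixed ketal.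

## Compound list

1 | 2,6-dihydroxybenzaldehyde | O=Cc1c(O)cccc1O | starting material
2 | 2,6-bis(methoxymethoxy)benzaldehyde | O=Cc1c(OCOC)cccc1OCOC | intermediate
3 | (E)-4-methoxypent-3-en-2-one | CO/C(C)=C/C(C)=O | starting material
4 | (E)-4-methoxy-2-(trimethylsilyloxy)penta-1,3-diene | C=C(O[Si](C)(C)C)/C=C(\C)OC | intermediate
5 | (1R,4E)-1-[2,6-bis(methoxymethoxy)phenyl]-5-methoxy-1-(trimethylsilyloxy)hex-4-en-3-one | CO/C(C)=C/C(=O)C[C@@H](O[Si](C)(C)C)c1c(OCOC)cccc1OCOC | intermediate
6 | (2R)-2-[2,6-bis(methoxymethoxy)phenyl]-6-methyl-2,3-dihydro-4H-pyran-4-one | CC1=CC(=O)C[C@@H](O1)c1c(OCOC)cccc1OCOC | intermediate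
7 | {(2R)-2-[2,6-bis(methoxymethoxy)phenyl]-4-oxo-3,4-dihydro-2H-pyran-6-yl}acetic acid | OC(=O)CC1=CC(=O)C[C@@H](O1)c1c(OCOC)cccc1OCOC | intermediate
8 | prenyl bromide (1-bromo-3-methylbut-2-ene) | CC(C)=CCBr | starting material
9 | 2-{(2R)-2-[2,6-bis(methoxymethoxy)phenyl]-4-oxo-3,4-dihydro-2H-pyran-6-yl}-5-methylhex-4-enoic acid (both epimers at the chain carbon) | OC(=O)C(CC=C(C)C)C1=CC(=O)C[C@@H](O1)c1c(OCOC)cccc1OCOC | intermediate
10 | mono-tert-butyl malonate (3-tert-butoxy-3-oxopropanoic acid) | CC(C)(C)OC(=O)CC(=O)O | starting material
11 | 2-{(2R)-2-[2,6-bis(methoxymethoxy)phenyl]-4-oxo-3,4-dihydro-2H-pyran-6-yl}-1-(1H-imidazol-1-yl)-5-methylhex-4-en-1-one | O=C(n1ccnc1)C(CC=C(C)C)C1=CC(=O)C[C@@H](O1)c1c(OCOC)cccc1OCOC | intermediate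
12 | tert-butyl 4-{(2R)-2-[2,6-bis(methoxymethoxy)phenyl]-4-oxo-3,4-dihydro-2H-pyran-6-yl}-7-methyl-3-oxooct-6-enoate (both epimers at C4 of the chain) | CC(C)(C)OC(=O)CC(=O)C(CC=C(C)C)C1=CC(=O)C[C@@H](O1)c1c(OCOC)cccc1OCOC | intermediate
13 | 4-{(2R)-2-[2,6-bis(methoxymethoxy)phenyl]-4-oxo-3,4-dihydro-2H-pyran-6-yl}-7-methyl-3-oxoocta-1,6-dien-1-one (acylketene) | O=C=CC(=O)C(CC=C(C)C)C1=CC(=O)C[C@@H](O1)c1c(OCOC)cccc1OCOC | intermediate
14 | (2R)-2-[2,6-bis(methoxymethoxy)phenyl]-5,7-dihydroxy-8-(3-methylbut-2-en-1-yl)-2,3-dihydro-4H-chromen-4-one | Oc1cc(O)c(CC=C(C)C)c2O[C@H](CC(=O)c12)c1c(OCOC)cccc1OCOC | intermediate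
15 | 3-methylbut-2-enal | CC(C)=CC=O | starting material
16 | ortho-quinone methide: the 6-(3-methylbut-2-en-1-ylidene)-7-oxo dienone tautomer of 14 condensed with 15 at C6 | CC(C)=CC=C1C(=O)C(CC=C(C)C)=C2O[C@H](CC(=O)C2=C1O)c1c(OCOC)cccc1OCOC | intermediate
17 | (8R)-8-[2,6-bis(methoxymethoxy)phenyl]-5-hydroxy-2,2-dimethyl-10-(3-methylbut-2-en-1-yl)-7,8-dihydro-2H,6H-pyrano[3,2-g]chromen-6-one | Oc1c2C=CC(C)(C)Oc2c(CC=C(C)C)c2O[C@H](CC(=O)c12)c1c(OCOC)cccc1OCOC | intermediate
18 | (8R)-8-[2,6-bis(methoxymethoxy)phenyl]-5-methoxy-2,2-dimethyl-10-(3-methylbut-2-en-1-yl)-7,8-dihydro-2H,6H-pyrano[3,2-g]chromen-6-one | COc1c2C=CC(C)(C)Oc2c(CC=C(C)C)c2O[C@H](CC(=O)c12)c1c(OCOC)cccc1OCOC | intermediate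
19 | (8R)-8-(2,6-dihydroxyphenyl)-5-methoxy-2,2-dimethyl-10-(3-methylbut-2-en-1-yl)-7,8-dihydro-2H,6H-pyrano[3,2-g]chromen-6-one (open keto form) | COc1c2C=CC(C)(C)Oc2c(CC=C(C)C)c2O[C@H](CC(=O)c12)c1c(O)cccc1O | intermediate
20 | CNP0170313.2: hemiketal of 19 in which one ring B phenol oxygen bridges to C4 (C2 R, C4 R, flavanone numbering; 5-methoxy, 8-prenyl, 6,7-fused 2,2-dimethylpyran, free 6'-OH and 4-OH) | COc1c2c(c(CC=C(C)C)c3c1[C@@]1(O)C[C@@H](O3)c3c(O)cccc3O1)OC(C)(C)C=C2 | target

Total steps: 10. Longest linear sequence: 9 steps (1, 3, 4, 5, 6, 7, 8, 9, 10, from 2,6-dihydroxybenzaldehyde); step 2 is a one-step side branch.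

## Least certain steps

**Step 7 (key step).** The most likely failure is consumption of the acylketene by bimolecular paths (dimerisation, re-addition of tert-butanol, O-acylation of the phenols of 14) before the chain adopts the dienylketene geometry, since enolisation of C7 toward the substituted C8 may be slow.

The fallback uses known chemistry and changes the approach to a chalcone route with resolution. It sets out from 2 (with 8) and comes back at 14. Commercial 2,4,6-trihydroxyacetophenone is C-prenylated with 8 (DBU, THF) to 1-[2,4,6-trihydroxy-3-(3-methylbut-2-en-1-yl)phenyl]ethanone F1. The 4- and 6-hydroxyls are allylated (allyl bromide, K2CO3, acetone), leaving the hindered chelated 2-OH, to give 1-[2-hydroxy-3-(3-methylbut-2-en-1-yl)-4,6-bis(prop-2-en-1-yloxy)phenyl]ethanone F2. Claisen–Schmidt condensation of F2 with 2 (KOH, EtOH) gives the chalcone F3. NaOAc in refluxing EtOH closes it by oxa-Michael addition to the racemic bis-allyl flavanone F4. Pd(PPh3)4 with morpholine removes the allyl groups to give the racemic dihydroxy flavanone F5. Preparative chromatography on a cellulose tris(3,5-dimethylphenylcarbamate) stationary phase then separates the (2R) enantiomer, which is 14.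

**Step 3.** The most likely failure is poor facial selectivity or low conversion, because the aldehyde is electron-rich and ortho,ortho-disubstituted and its acetal oxygens can compete for titanium; partial loss of an acetal during the acid cyclisation is a lesser risk.

The fallback sets C2 with a stoichiometric chiral reagent and builds ring C by cyclodehydration. It sets out from 2 and comes back at 6. Methallylboration of 2 with the antipode of Ipc2B(methallyl) expected to give the (R)-carbinol (Et2O, −78 °C, then NaOH/H2O2) gives (1R)-1-[2,6-bis(methoxymethoxy)phenyl]-3-methylbut-3-en-1-ol F6. Cleavage of the alkene with OsO4 (cat.) and NaIO4 (2,6-lutidine, dioxane/water) gives (4R)-4-[2,6-bis(methoxymethoxy)phenyl]-4-hydroxybutan-2-one F7. Treatment with LiN(iPr)2 (2.2 equiv) and then N-methoxy-N-methylacetamide acylates the methyl-side enolate of the aldolate to give (6R)-6-[2,6-bis(methoxymethoxy)phenyl]-6-hydroxyhexane-2,4-dione F8. Pyridinium p-toluenesulfonate in CH2Cl2 cyclodehydrates F8 to 6.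

**Step 4.** The most likely failure is deprotonation at C3 (the kinetically preferred α' site of a vinylogous ester) in place of the methyl group; during equilibration the C3 enolate could also open ring C by β-elimination and erode the enantiomeric purity.

The fallback avoids enolate chemistry on the pyranone by carboxylating before ring C exists. It sets out from 2 and comes back at 7. It passes through F6, F7 and F8 as described for step 3. F8 is converted with LiN(iPr)2 (3.3 equiv) to its alkoxide–diketone dianion, which CO2 carboxylates at the terminal methyl carbon (the usual site for β-diketone dianions) to give (7R)-7-[2,6-bis(methoxymethoxy)phenyl]-7-hydroxy-3,5-dioxoheptanoic acid F9. Cold dilute acid then cyclodehydrates F9, the C7 hydroxyl adding to the C3 carbonyl, to give 7.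

**Step 8.** The most likely failure is loss of regiocontrol in the electrocyclisation (closure through O5 in place of O7), or slow erosion of the C2 configuration by reversible opening of ring C under the warm amine-salt conditions.

The fallback fixes the oxygen before the carbon. It sets out from 14 and comes back at 17. The non-chelated, more acidic 7-OH is propargylated with 2-methylbut-3-yn-2-yl trifluoroacetate (DBU, CuCl2 cat., MeCN, 0 °C) to give (2R)-2-[2,6-bis(methoxymethoxy)phenyl]-5-hydroxy-7-[(2-methylbut-3-yn-2-yl)oxy]-8-(3-methylbut-2-en-1-yl)-2,3-dihydro-4H-chromen-4-one F10. Heating F10 in xylene at 130 °C brings about the aromatic propargyl Claisen rearrangement to C6 (C8 is blocked), a 1,5-hydrogen shift and oxa-6π closure, giving 17.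

## Further compounds

F1 | step 7 | 1-[2,4,6-trihydroxy-3-(3-methylbut-2-en-1-yl)phenyl]ethanone | CC(=O)c1c(O)cc(O)c(CC=C(C)C)c1O
F2 | step 7 | 1-[2-hydroxy-3-(3-methylbut-2-en-1-yl)-4,6-bis(prop-2-en-1-yloxy)phenyl]ethanone | CC(=O)c1c(OCC=C)cc(OCC=C)c(CC=C(C)C)c1O
F3 | step 7 | (2E)-3-[2,6-bis(methoxymethoxy)phenyl]-1-[2-hydroxy-3-(3-methylbut-2-en-1-yl)-4,6-bis(prop-2-en-1-yloxy)phenyl]prop-2-en-1-one | O=C(/C=C/c1c(OCOC)cccc1OCOC)c1c(OCC=C)cc(OCC=C)c(CC=C(C)C)c1O
F4 | step 7 | racemic 2-[2,6-bis(methoxymethoxy)phenyl]-8-(3-methylbut-2-en-1-yl)-5,7-bis(prop-2-en-1-yloxy)-2,3-dihydro-4H-chromen-4-one | C=CCOc1cc(OCC=C)c(CC=C(C)C)c2OC(CC(=O)c12)c1c(OCOC)cccc1OCOC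
F5 | step 7 | racemic 2-[2,6-bis(methoxymethoxy)phenyl]-5,7-dihydroxy-8-(3-methylbut-2-en-1-yl)-2,3-dihydro-4H-chromen-4-one | Oc1cc(O)c(CC=C(C)C)c2OC(CC(=O)c12)c1c(OCOC)cccc1OCOC
F6 | step 3 | (1R)-1-[2,6-bis(methoxymethoxy)phenyl]-3-methylbut-3-en-1-ol | CC(=C)C[C@@H](O)c1c(OCOC)cccc1OCOC
F7 | step 3 | (4R)-4-[2,6-bis(methoxymethoxy)phenyl]-4-hydroxybutan-2-one | CC(=O)C[C@@H](O)c1c(OCOC)cccc1OCOC
F8 | step 3 | (6R)-6-[2,6-bis(methoxymethoxy)phenyl]-6-hydroxyhexane-2,4-dione | CC(=O)CC(=O)C[C@@H](O)c1c(OCOC)cccc1OCOC
F9 | step 4 | (7R)-7-[2,6-bis(methoxymethoxy)phenyl]-7-hydroxy-3,5-dioxoheptanoic acid | OC(=O)CC(=O)CC(=O)C[C@@H](O)c1c(OCOC)cccc1OCOC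
F10 | step 8 | (2R)-2-[2,6-bis(methoxymethoxy)phenyl]-5-hydroxy-7-[(2-methylbut-3-yn-2-yl)oxy]-8-(3-methylbut-2-en-1-yl)-2,3-dihydro-4H-chromen-4-one | Oc1cc(OC(C)(C)C#C)c(CC=C(C)C)c2O[C@H](CC(=O)c12)c1c(OCOC)cccc1OCOC
A1 | alternative 1 | 2-(trimethylsilyl)ethyl ether of 20 at the free ring B phenol | COc1c2c(c(CC=C(C)C)c3c1[C@@]1(O)C[C@@H](O3)c3c(OCC[Si](C)(C)C)cccc3O1)OC(C)(C)C=C2
A2 | alternative 1 | (8R)-5-methoxy-2,2-dimethyl-10-(3-methylbut-2-en-1-yl)-8-{[2-(trimethylsilyl)ethoxy]ethynyl}-7,8-dihydro-2H,6H-pyrano[3,2-g]chromen-6-one | COc1c2C=CC(C)(C)Oc2c(CC=C(C)C)c2O[C@H](CC(=O)c12)C#COCC[Si](C)(C)C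
A3 | alternative 1 | cyclobut-2-en-1-one | O=C1C=CC1
A4 | alternative 2 | bridged hemiketal with a cyclohexenone in place of ring B | COc1c2c(c(CC=C(C)C)c3c1[C@@]1(O)C[C@@H](O3)C3=C(CCCC3=O)O1)OC(C)(C)C=C2
A5 | alternative 2 | 5-methoxy-2,2-dimethyl-10-(3-methylbut-2-en-1-yl)-6-oxo-2H,6H-pyrano[3,2-g]chromene-7-carboxylic acid | COc1c2C=CC(C)(C)Oc2c(CC=C(C)C)c2occ(C(=O)O)c(=O)c12
A6 | alternative 2 | cyclohexane-1,3-dione | O=C1CCCC(=O)C1
A7 | alternative 3 | 5-methoxy-2-(3-methylbut-2-en-1-yl)-3-{(1R)-1-[2,6-bis(methoxymethoxy)phenyl]-3-(tert-butyldimethylsilyloxy)propoxy}phenol | COc1cc(O)c(CC=C(C)C)c(O[C@H](CCO[Si](C)(C)C(C)(C)C)c2c(OCOC)cccc2OCOC)c1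
A8 | alternative 3 | 1-diazo-3-methoxybut-3-en-2-one | COC(=C)C(=O)C=[N+]=[N-]
A9 | alternative 3 | (1R)-1-[2,6-bis(methoxymethoxy)phenyl]-3-(tert-butyldimethylsilyloxy)propyl 5-methylhex-4-en-1-ynyl ether | CC(C)=CCC#CO[C@H](CCO[Si](C)(C)C(C)(C)C)c1c(OCOC)cccc1OCOC
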